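## Retrosynthetic overview

1. Ring A is the fused oxygenated benzene ring (C4a to C8a), ring B the carbocycle C1 to C4, and ring C the pendant guaiacyl ring on C1. Target 17 comes from LiAlH4 reduction of the all-trans diester 16, which comes from bromo diester 14 by hydrogenolysis of a temporary C8 bromine and methoxide equilibration of C2 and C3.
2. Ring B is formed last, in one flask, by making C1–C2 and C4–C4a. This joins diarylmethanol 6 (rings A and C already linked at C1) to a five-carbon methylidenesuccinate unit delivered as silyl ketene acetal 9 of methyl paraconate.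
3. Enabling feature: C1 is the benzylic carbon para to the hydroxyl of ring C, so it ionises to a para-quinone methide (electrophilic C1). C4a–H of ring A lies para to the C7 hydroxyl and ortho to the C5 methoxy group (nucleophilic C4a). The rival site C8, ortho to the C7 hydroxyl, is blocked by bromine.
4. Temporary ring: the paraconate lactone (an O–C4 bond absent from the target) makes C2 the only nucleophilic carbon of the C5 unit. It is cleaved in the cascade to release the C3=C4 acrylate that ring A then attacks.
5. Stereochemistry: C1 is set by a chiral phosphoric acid in the key step. C2 and C3, both alpha to esters, are set afterwards by equilibration to the all-equatorial isomer.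

Key step: step 5

Assumptions: 3 and racemic paraconic acid 7 are taken as commercially available (7 as the racemate because its stereocenter is erased in step 5), and TRIP is defined as the enantiomer that gives the (R) configuration at C1.

## Route

Step 1
Reactants: 1 3-hydroxy-4,5-dimethoxybenzaldehyde
Product: 2 2-bromo-3-hydroxy-4,5-dimethoxybenzaldehyde
Conditions: Br2, NaOAc, AcOH, 20 °C
Reagents that add atoms: bromine, BrBr
Why: Electrophilic aromatic bromination should occur at the position ortho to the free hydroxyl and para to the 5-methoxy group, the doubly activated site at which phenolic benzaldehydes of this type are brominated, which installs the bromine that later blocks C8 of ring A.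

Step 2
Reactants: 2 2-bromo-3-hydroxy-4,5-dimethoxybenzaldehyde; 3 (4-bromo-2-methoxyphenoxy)(tert-butyl)dimethylsilane
Product: 6 (2-bromo-3-hydroxy-4,5-dimethoxyphenyl)(4-hydroxy-3-methoxyphenyl)methanol (racemic), via aryllithium 4 (not isolated), via silyl-protected carbinol 5 (not isolated)
Conditions: 2 with NaH, THF, 0 °C; 3 with n-BuLi, THF, −78 °C; combine, −78 → 0 °C; then Bu4NF, 0 °C; aqueous NH4Cl
Reagents that add atoms: none
Why: Bromine–lithium exchange of 3 and 1,2-addition of aryllithium 4 to the sodium phenoxide of 2 (carbonyl addition should outpace exchange with the aryl bromide of 2 at −78 °C) give the carbinol, whose silyl ether is cleaved by fluoride in the same flask; the carbinol center is racemic and is erased when the para-quinone methide forms in step 5.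

Step 3
Reactants: 7 paraconic acid (racemic 5-oxotetrahydrofuran-3-carboxylic acid)
Product: 8 methyl 5-oxotetrahydrofuran-3-carboxylate (racemic methyl paraconate)
Conditions: MeI, KHCO3, DMF, 20 °C
Reagents that add atoms: iodomethane, CI
Why: SN2 O-alkylation of the carboxylate under bicarbonate conditions should esterify the acid while leaving the lactone closed.

Step 4
Reactants: 8 methyl 5-oxotetrahydrofuran-3-carboxylate
Product: 9 methyl 5-[(trimethylsilyl)oxy]-2,3-dihydrofuran-3-carboxylate (racemic)
Conditions: LiN(iPr)2, Me3SiCl, THF, −78 °C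
Reagents that add atoms: chlorotrimethylsilane, C[Si](C)(C)Cl
Why: Kinetic deprotonation with in situ O-silylation should take the less hindered and more acidic lactone alpha-methylene proton in preference to the tertiary ester alpha-proton, giving the cyclic silyl ketene acetal whose only nucleophilic carbon is the future C2.

Step 5
Reactants: 6 (2-bromo-3-hydroxy-4,5-dimethoxyphenyl)(4-hydroxy-3-methoxyphenyl)methanol; 9 methyl 5-[(trimethylsilyl)oxy]-2,3-dihydrofuran-3-carboxylate
Product: 14 dimethyl (1R)-8-bromo-7-hydroxy-1-(4-hydroxy-3-methoxyphenyl)-5,6-dimethoxy-1,2,3,4-tetrahydronaphthalene-2,3-dicarboxylate (C2/C3 epimer mixture), via para-quinone methide 10 (not isolated), via lactone adduct 11 (not isolated), via itaconate half-ester 12 (not isolated), via tetralin half-ester acid 13 (not isolated)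
Conditions: 9 (2.5 equiv), TRIP (chiral phosphoric acid, 10 mol%, enantiomer chosen for the C1 configuration of 14), CH2Cl2, 0 °C; then DBU, 0 → 20 °C; then CF3SO3H, (CF3)2CHOH, 0 → 20 °C; then MeOH, 40 °C
Reagents that add atoms: methanol, CO
Why: Proposed new method: the phosphoric acid dehydrates 6 to para-quinone methide 10 and, hydrogen-bonded to its carbonyl oxygen, steers the lactone alpha-carbon of 9 onto one face of C1 in a Mukaiyama-type 1,6-addition (C1–C2 bond, adduct 11); DBU then opens the paraconate ring by E1cB loss of the carboxylate from C4, as in the ring-opening stage of a Stobbe condensation, to give acrylate 12, and CF3SO3H closes ring B by Friedel–Crafts conjugate addition of C4a to C4 (13) before acidic methanol esterifies the C2 acid. The closest known reaction types are chiral phosphoric acid-catalysed 1,6-additions of carbon nucleophiles to para-quinone methides generated in situ from para-hydroxybenzhydrols, the Stobbe lactone opening and acid-mediated intramolecular hydroarylation of acrylates; what is new is the silyl ketene acetal as nucleophile in the asymmetric addition and the telescoping into a formal [3+3] annulation. Ring B closes in a 6-endo-trig mode, C4a attacking the CH2 terminus of the 2-substituted acrylate rather than its substituted alpha-carbon. The only stereocenter that must be set here is C1, controlled by the chiral phosphate bound to the quinone methide; C2 and C3 are alpha-ester centers left uncontrolled on purpose (racemic 9 is therefore sufficient) and are corrected in step 7. The step needs three selectivities: attack at C4a and not C8 (secured by the C8 bromine), closure by ring A and not ring C (C4a is para to a hydroxyl and ortho to a methoxy group, whereas the free positions of ring C next to C1 are meta to its hydroxyl), and bonding through C2 and not C4 of the succinate unit (secured by the lactone ring of 9).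

Step 6
Reactants: 14 dimethyl (1R)-8-bromo-7-hydroxy-1-(4-hydroxy-3-methoxyphenyl)-5,6-dimethoxy-1,2,3,4-tetrahydronaphthalene-2,3-dicarboxylate
Product: 15 dimethyl (1R)-7-hydroxy-1-(4-hydroxy-3-methoxyphenyl)-5,6-dimethoxy-1,2,3,4-tetrahydronaphthalene-2,3-dicarboxylate (C2/C3 epimer mixture)
Conditions: H2 (1 atm), Pd/C, NaOAc, MeOH, 20 °C
Reagents that add atoms: none
Why: Catalytic hydrogenolysis of the aryl C–Br bond with acetate as HBr scavenger should remove the blocking group without touching the esters, the phenols or the C1 stereocenter, and doing it before equilibration avoids any bias from the peri bromine.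

Step 7
Reactants: 15 dimethyl (1R)-7-hydroxy-1-(4-hydroxy-3-methoxyphenyl)-5,6-dimethoxy-1,2,3,4-tetrahydronaphthalene-2,3-dicarboxylate (epimer mixture)
Product: 16 dimethyl (1R,2S,3S)-7-hydroxy-1-(4-hydroxy-3-methoxyphenyl)-5,6-dimethoxy-1,2,3,4-tetrahydronaphthalene-2,3-dicarboxylate
Conditions: NaOMe, MeOH, 65 °C; then aqueous NH4Cl
Reagents that add atoms: none
Why: Base-mediated epimerisation through the ester enolates reversibly inverts C2 and C3 while the non-acidic C1–H is untouched, so the mixture should converge on the all-equatorial 1,2-trans-2,3-trans diester, which sets C2 (S) and C3 (S) under thermodynamic control relative to C1.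

Step 8
Reactants: 16 dimethyl (1R,2S,3S)-7-hydroxy-1-(4-hydroxy-3-methoxyphenyl)-5,6-dimethoxy-1,2,3,4-tetrahydronaphthalene-2,3-dicarboxylate
Product: 17 [(1R,2S,3S)-7-hydroxy-1-(4-hydroxy-3-methoxyphenyl)-3-(hydroxymethyl)-5,6-dimethoxy-1,2,3,4-tetrahydronaphthalen-2-yl]methanol (target)
Conditions: LiAlH4, THF, 0 → 65 °C; then H2O, aqueous NaOH
Reagents that add atoms: none
Why: Hydride reduction of both methyl esters to primary alcohols should proceed without epimerisation because carbonyl addition is faster than enolisation, giving the target diol with the three centers unchanged.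

## Compound list

1 | 3-hydroxy-4,5-dimethoxybenzaldehyde | O=Cc1cc(O)c(OC)c(OC)c1 | starting material
2 | 2-bromo-3-hydroxy-4,5-dimethoxybenzaldehyde | O=Cc1cc(OC)c(OC)c(O)c1Br | intermediate
3 | (4-bromo-2-methoxyphenoxy)(tert-butyl)dimethylsilane | COc1cc(Br)ccc1O[Si](C)(C)C(C)(C)C | starting material
4 | [4-(tert-butyldimethylsilyloxy)-3-methoxyphenyl]lithium | [Li]c1ccc(O[Si](C)(C)C(C)(C)C)c(OC)c1 | intermediate
5 | (2-bromo-3-hydroxy-4,5-dimethoxyphenyl)[4-(tert-butyldimethylsilyloxy)-3-methoxyphenyl]methanol (racemic) | COc1cc(C(O)c2cc(OC)c(OC)c(O)c2Br)ccc1O[Si](C)(C)C(C)(C)C | intermediate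
6 | (2-bromo-3-hydroxy-4,5-dimethoxyphenyl)(4-hydroxy-3-methoxyphenyl)methanol (racemic) | COc1cc(C(O)c2cc(OC)c(OC)c(O)c2Br)ccc1O | intermediate
7 | paraconic acid, 5-oxotetrahydrofuran-3-carboxylic acid (racemic) | O=C1CC(C(=O)O)CO1 | starting material
8 | methyl 5-oxotetrahydrofuran-3-carboxylate (racemic) | COC(=O)C1COC(=O)C1 | intermediate
9 | methyl 5-[(trimethylsilyl)oxy]-2,3-dihydrofuran-3-carboxylate (racemic) | COC(=O)C1COC(O[Si](C)(C)C)=C1 | intermediate
10 | 4-[(2-bromo-3-hydroxy-4,5-dimethoxyphenyl)methylidene]-2-methoxycyclohexa-2,5-dien-1-one | COC1=CC(=Cc2cc(OC)c(OC)c(O)c2Br)C=CC1=O | intermediate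
11 | methyl 4-[(R)-(2-bromo-3-hydroxy-4,5-dimethoxyphenyl)(4-hydroxy-3-methoxyphenyl)methyl]-5-oxotetrahydrofuran-3-carboxylate (lactone centers as a mixture) | COc1cc([C@H](c2cc(OC)c(OC)c(O)c2Br)C2C(=O)OCC2C(=O)OC)ccc1O | intermediate
12 | 2-[(R)-(2-bromo-3-hydroxy-4,5-dimethoxyphenyl)(4-hydroxy-3-methoxyphenyl)methyl]-3-(methoxycarbonyl)but-3-enoic acid (C2 as a mixture) | COc1cc([C@H](c2cc(OC)c(OC)c(O)c2Br)C(C(=O)O)C(=C)C(=O)OC)ccc1O | intermediate
13 | (1R)-8-bromo-7-hydroxy-1-(4-hydroxy-3-methoxyphenyl)-5,6-dimethoxy-3-(methoxycarbonyl)-1,2,3,4-tetrahydronaphthalene-2-carboxylic acid (C2/C3 as a mixture) | COc1cc([C@@H]2c3c(Br)c(O)c(OC)c(OC)c3CC(C(=O)OC)C2C(=O)O)ccc1O | intermediate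
14 | dimethyl (1R)-8-bromo-7-hydroxy-1-(4-hydroxy-3-methoxyphenyl)-5,6-dimethoxy-1,2,3,4-tetrahydronaphthalene-2,3-dicarboxylate (C2/C3 as a mixture) | COc1cc([C@@H]2c3c(Br)c(O)c(OC)c(OC)c3CC(C(=O)OC)C2C(=O)OC)ccc1O | intermediate
15 | dimethyl (1R)-7-hydroxy-1-(4-hydroxy-3-methoxyphenyl)-5,6-dimethoxy-1,2,3,4-tetrahydronaphthalene-2,3-dicarboxylate (C2/C3 as a mixture) | COc1cc([C@@H]2c3cc(O)c(OC)c(OC)c3CC(C(=O)OC)C2C(=O)OC)ccc1O | intermediate
16 | dimethyl (1R,2S,3S)-7-hydroxy-1-(4-hydroxy-3-methoxyphenyl)-5,6-dimethoxy-1,2,3,4-tetrahydronaphthalene-2,3-dicarboxylate | COc1cc([C@@H]2c3cc(O)c(OC)c(OC)c3C[C@H](C(=O)OC)[C@H]2C(=O)OC)ccc1O | intermediate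
17 | [(1R,2S,3S)-7-hydroxy-1-(4-hydroxy-3-methoxyphenyl)-3-(hydroxymethyl)-5,6-dimethoxy-1,2,3,4-tetrahydronaphthalen-2-yl]methanol | COc1cc([C@@H]2c3cc(O)c(OC)c(OC)c3C[C@H](CO)[C@H]2CO)ccc1O | target

## Step count and risks

Total steps: 8. Longest linear sequence: 6 steps (1, 2, 5, 6, 7, 8).

**Step 5 (Proposed new method).**
- What may go wrong: poor facial selectivity at C1 in the 1,6-addition; hydrolysis of the ketene acetal by the water released on quinone methide formation before it adds; incomplete E1cB opening of the lactone; ring closure through ring C or by acylation instead of conjugate addition; acid-mediated erosion of the C1 configuration.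
- Fallback (sets out from 6, comes back at 14), using individually precedented steps with the two bonds made separately:
  - Dimethyl itaconate is reduced at its non-conjugated ester (iBu2AlH, CH2Cl2, −78 °C) to methyl 2-methylidene-4-oxobutanoate F1.
  - 6 and F1 are joined by aminocatalytic SN1-type alpha-alkylation of the aldehyde ((S)-alpha,alpha-diphenylprolinol trimethylsilyl ether, 4-nitrobenzoic acid, CH2Cl2). This should give methyl (3S,4R)-4-(2-bromo-3-hydroxy-4,5-dimethoxyphenyl)-3-formyl-4-(4-hydroxy-3-methoxyphenyl)-2-methylidenebutanoate F2. The diarylmethine epimers are separated at this stage, so that only the (R)-C1 series is carried on.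
  - Pinnick oxidation (NaClO2, NaH2PO4, 2-methyl-2-butene) gives acid 12 as a single C2 epimer.
  - CF3SO3H in (CF3)2CHOH followed by methanol, run as a separate step, closes ring B and esterifies to return 14.

**Step 4.**
- What may go wrong: deprotonation at the ester alpha-carbon instead of the lactone alpha-carbon, which triggers E1cB ring opening before silylation.
- Fallback (sets out from 7, comes back at 11):
  - The free acid 7 is treated with two equivalents of LiN(iPr)2 and then Me3SiCl. The carboxylate formed first makes the adjacent C–H non-acidic and cannot eliminate, so only the lactone alpha-position is enolised, giving trimethylsilyl 5-[(trimethylsilyl)oxy]-2,3-dihydrofuran-3-carboxylate F3.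
  - F3 is added to 6 under TRIP (enantiomer chosen for the C1 configuration of F4) as in step 5 and, after aqueous work-up, should give 4-[(R)-(2-bromo-3-hydroxy-4,5-dimethoxyphenyl)(4-hydroxy-3-methoxyphenyl)methyl]-5-oxotetrahydrofuran-3-carboxylic acid F4.
  - Fischer esterification (MeOH, catalytic H2SO4) converts F4 into 11, which is taken through the DBU, CF3SO3H and methanol stages of step 5.

**Step 1.**
- What may go wrong: bromination para to the hydroxyl (the position needed later for ring closure) or dibromination.
- Fallback (sets out from 1, comes back at 2), replacing electrophilic substitution by directed metalation: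
  - 1 is protected (MeOCH2Cl, iPr2NEt) as 3,4-dimethoxy-5-(methoxymethoxy)benzaldehyde F5.
  - The aldehyde is masked in situ as its alpha-amino alkoxide with lithium N,N,N'-trimethylethylenediamide and lithiated with n-BuLi between that group and the methoxymethoxy group. A quench with BrCl2C–CCl2Br gives 2-bromo-4,5-dimethoxy-3-(methoxymethoxy)benzaldehyde F6.
  - HCl in MeOH removes the acetal and returns 2.

Further compounds

F1 | step 5 | methyl 2-methylidene-4-oxobutanoate | COC(=O)C(=C)CC=O
F2 | step 5 | methyl (3S,4R)-4-(2-bromo-3-hydroxy-4,5-dimethoxyphenyl)-3-formyl-4-(4-hydroxy-3-methoxyphenyl)-2-methylidenebutanoate | COc1cc([C@H](c2cc(OC)c(OC)c(O)c2Br)[C@H](C=O)C(=C)C(=O)OC)ccc1O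
F3 | step 4 | trimethylsilyl 5-[(trimethylsilyl)oxy]-2,3-dihydrofuran-3-carboxylate | C[Si](C)(C)OC(=O)C1COC(O[Si](C)(C)C)=C1
F4 | step 4 | 4-[(R)-(2-bromo-3-hydroxy-4,5-dimethoxyphenyl)(4-hydroxy-3-methoxyphenyl)methyl]-5-oxotetrahydrofuran-3-carboxylic acid | COc1cc([C@H](c2cc(OC)c(OC)c(O)c2Br)C2C(=O)OCC2C(=O)O)ccc1O
F5 | step 1 | 3,4-dimethoxy-5-(methoxymethoxy)benzaldehyde | O=Cc1cc(OC)c(OC)c(OCOC)c1
F6 | step 1 | 2-bromo-4,5-dimethoxy-3-(methoxymethoxy)benzaldehyde | O=Cc1cc(OC)c(OC)c(OCOC)c1Br
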